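**Remark (assumption):** the target has no stereocentre, no stereogenic axis and no stereogenic double bond. It is achiral, so "the single enantiomer given" is taken as the one constitution shown, and no step has to set configuration.

**Route in one sentence:** an oxa-Fischer key step, i.e. the acid-triggered [3,3]-sigmatropic rearrangement and cyclisation of the N-aryloxy enamine formed in the flask from a pyrano-fused 4-hydroxycoumarin and an O-aryl hydroxylamine.

## Structural features

The target is an almost planar pentacycle: a coumestan (6H-benzofuro[3,2-c]chromen-6-one) with benzene ring A (C1–C4, C4a, C11b), lactone ring B (O5, C6(=O), C6a), furan ring C (C6a, C6b, C10a, O11, C11a) and benzene ring D (C6b–C10a). A 2,2-dimethyl-3,4-dihydro-2H-pyran (ring E) is fused across C1–C2, with its oxygen on C1 and its CH2 on C2. Ring A is a phloroglucinol unit substituted everywhere except C4–H; its three oxygens have three different roles (ring-E ether on C1, OMe on C3, lactone O5 on C4a). Ring D is a resorcinol unit: O11 sits on C10a and the free OH on C9, para to C6b, so catechol/o-quinone annulations do not apply. The only sp3 atoms are CH2CH2CMe2 and OMe. The fragile groups are the lactone (opened by hydroxide or alkoxide, reclosed by acid), the free phenol, the oxidisable trioxygenated ring A and the tertiary alkyl aryl ether of ring E. The real difficulty is the tetrasubstituted C6a=C11a unit shared by lactone and furan. The C6a–C6b bond joins the α-carbon of a β-oxo lactone to the ortho carbon of a phenol, two carbons that are both nucleophilic, and O11–C11a must be closed next to the C1 oxygen. The key step exploits exactly this feature: ring C is an enol (C6a=C11a–O) fused to a phenol (C6b=C10a–O11), so an N–O tether between C11a and C10a lets a [3,3] shift form C6a–C6b and then O11–C11a.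

## Logic of the disconnections

**14 ⇒ 13.** Cut: the O–CH2Ph bond on the C9 oxygen, a protecting group and not a skeletal bond. Reason: the D-ring oxygen must be masked while the aryl–O–N bond is made with copper, because a free phenol would itself be O-arylated; an ether larger than OH next to C2' also helps to steer the key step. Gain: none in skeleton, at the cost of one step. Demand: cleavage without touching the lactone or the other ethers; neutral hydrogenolysis should meet it.

**13 ⇒ 6 + 10 (key disconnection).** Cut: C6a–C6b and O11–C11a, the two furan bonds that do not belong to ring D. In the forward sense the C–C bond arises from 11 by a [3,3] shift in which the N–O bond breaks, and the C–O bond arises from 12 by closure with loss of ammonia. Reason: C6a and C6b are both nucleophilic in their parent enol and phenol, so no simple ionic union exists. An N–O tether makes the union pericyclic and serves as the internal oxidant. O11 is brought in by 10, and the original oxygen on that carbon of 6 leaves as water. Gain: a pentacycle goes back to a tricycle and a simple benzene derivative, with no halogenation and no metal. Demand: condensation only at the ketone-like carbon of 6, rearrangement to C6' and not C2' of 10, and complete deaminative ring closure.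

**10 ⇒ 9 ⇒ 7 + 8.** Cut: the two N–C(=O) bonds (9 to 10), then the aryl C1'–O bond (9 to 7 + 8). Reason: an aryl–O–NH2 unit is most directly made by oxidative coupling of an N–OH donor with an aryl boron compound, with the nitrogen masked as an imide. Gain: two commercial compounds. Demand: the N–O bond must survive the unmasking, and the benzyl ether must be inert to copper(II) and hydrazine.

**6 ⇒ 4.** Cut: C6–O5 and C6–C6a, so that the lactone carbonyl carbon is taken out as a carbonate unit; the forward reaction passes through 5. Reason: the ketone carbon of 4 becomes C11a and its methyl carbon becomes C6a, so both nucleophilic sites needed for ring B are already in place. Gain: ring B is removed and a bicyclic ketone with one free phenol remains. Demand: C-acylation of a ketone flanked by two ortho oxygens, then lactonisation onto the only free OH.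

**4 ⇒ 1 + 2.** Cut: the aryl C2–CH2 bond and the O–CMe2 bond of ring E; the forward reaction passes through 3. Reason: 1 is C2v-symmetric, so its two free ring carbons are equivalent. The new chain lands between one OH and the OMe group, so only one oxygen can close the ring. The symmetry of 1 thus fixes which oxygen becomes the ring-E ether, which the lactone oxygen and which stays OMe. Gain: two commercial compounds and no protecting group on ring A. Demand: the reaction must stop after one annulation.

## Other disconnections considered

**Alternative 1:** the first that comes to mind. Cut O11–C10a last: arylate 6 at its C9 (for example via its iodonium ylide or 9-iodide and a para-benzyloxyphenyl boron reagent) to give the 3-aryl-4-hydroxycoumarin A1. The forward key step would be an oxidative C–O ring closure of A1 to 13 with Fe(III), Cu(II) or Pd(II). Grounds for preferring the chosen plan: the C–H to be oxygenated in A1 is meta to the only donor of ring D, whereas radical-cation closures work best with a donor para to that site. The trioxygenated ring A with its free C–H is the more oxidisable arene. The non-oxidative variant (2'-oxygenated aryl, unmasking, cyclodehydration) avoids this but needs a differentially protected building block and two further steps. In both variants the C–C and C–O bonds are made in separate operations after activation of 6.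

**Alternative 2:** cut three bonds, O11–C11a, C6–C6a and C6–O5. The forward key step would be a Pd(II)-catalysed oxidative carbonylative double cyclisation (5-endo oxypalladation, CO insertion, lactonisation) of the bis(ortho-hydroxyaryl)acetylene A2, with CO supplying C6. This closes two rings in one operation and is attractive. Grounds for preferring the chosen plan: both ortho-hydroxyaryl groups of A2 can start the sequence, and attack by the ring-A hydroxyl gives the constitutional isomer with rings A and D exchanged. Only a modest electronic bias or additional protecting-group steps would separate the two paths. A2 also needs an aldehyde-to-alkyne homologation on a protected ring-A aldehyde, a Sonogashira coupling and selective deprotections, about nine steps against six.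

**Alternative 3:** cut only C6a–C6b. Convert 6 into its sulfonate A3, substitute with a meta-benzyloxyphenol to give the 4-aryloxycoumarin A4, and close the furan by a Pd(II)-mediated twofold C–H (dehydrogenative) coupling of A4 to 13. Grounds for preferring the chosen plan: this is the same union of two like-polarity carbons, but it needs two extra steps, a stoichiometric silver or copper oxidant above 100 °C, and faces the same C2'/C6' choice. Electrophilic palladation of the electron-rich ring-A C–H of A4 is a plausible competitor. The [3,3] route uses the N–O bond as internal oxidant, needs no metal and makes the C–C and C–O bonds in one step.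

Key step: step 5

## Route

**Step 1**
Reactants: 1 1-(2,6-dihydroxy-4-methoxyphenyl)ethan-1-one (2',6'-dihydroxy-4'-methoxyacetophenone); 2 isoprene (2-methylbuta-1,3-diene)
Product: 4 1-(7-hydroxy-5-methoxy-2,2-dimethyl-3,4-dihydro-2H-chromen-8-yl)ethan-1-one, via C-prenyl phenol 3 (not isolated)
Conditions: isoprene (1.1 equiv), Amberlyst 15, THF–heptane, 65 °C, sealed tube
Reagents that add atoms: none
Why: Acid-catalysed Friedel–Crafts prenylation followed by hydroalkoxylation (chromanylation): the dimethylallyl cation alkylates one of the two equivalent free ring carbons of 1 to give 3, whose alkene is protonated to the tertiary cation and trapped by the only adjacent OH (the other neighbour is OMe), so the ring fusion is unambiguous. The remaining OH is hydrogen-bonded to the acetyl group, which should slow a second annulation.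

**Step 2**
Reactants: 4 1-(7-hydroxy-5-methoxy-2,2-dimethyl-3,4-dihydro-2H-chromen-8-yl)ethan-1-one
Product: 6 10-hydroxy-5-methoxy-2,2-dimethyl-3,4-dihydro-2H,8H-pyrano[2,3-f]chromen-8-one, via β-keto ester 5 (not isolated)
Conditions: NaH (4 equiv), diethyl carbonate (5 equiv), toluene, 110 °C; then 1 M HCl
Reagents that add atoms: diethyl carbonate CCOC(=O)OCC
Why: Claisen condensation of the ketone enolate with diethyl carbonate gives 5, and the neighbouring phenoxide lactonises onto the ester; this is the standard 2-hydroxyacetophenone to 4-hydroxycoumarin synthesis, driven by formation of the stable sodium salt of the product.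

**Step 3**
Reactants: 7 N-hydroxyphthalimide; 8 [3-(benzyloxy)phenyl]boronic acid
Product: 9 2-[3-(benzyloxy)phenoxy]isoindoline-1,3-dione
Conditions: 8 (2 equiv), Cu(OAc)2 (1 equiv), pyridine (1.1 equiv), 4 Å MS, 1,2-dichloroethane, air, rt
Reagents that add atoms: none
Why: Chan–Lam-type copper(II)-mediated oxidative O-arylation of the N–OH group by the arylboronic acid (transmetalation, then C–O reductive elimination from a Cu(III) aryl); the benzyl ether is inert.

**Step 4**
Reactants: 9 2-[3-(benzyloxy)phenoxy]isoindoline-1,3-dione
Product: 10 O-[3-(benzyloxy)phenyl]hydroxylamine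
Conditions: N2H4·H2O (3 equiv), CHCl3–MeOH (9:1), rt; filtration; stored as the hydrochloride (HCl in Et2O)
Reagents that add atoms: none
Why: Ing–Manske hydrazinolysis removes the phthaloyl group as insoluble phthalhydrazide; the N–O bond and the benzyl ether should be untouched by hydrazine at room temperature.

**Step 5**
Reactants: 6 10-hydroxy-5-methoxy-2,2-dimethyl-3,4-dihydro-2H,8H-pyrano[2,3-f]chromen-8-one; 10 O-[3-(benzyloxy)phenyl]hydroxylamine (1.2 equiv, as hydrochloride)
Product: 13 9-(benzyloxy)-3-methoxy-6H-benzofuro[3,2-c]chromen-6-one bearing a 2,2-dimethyl-3,4-dihydro-2H-pyran ring fused across C1–C2 (ring O on C1), via ene-hydroxylamine 11 (not isolated), via aminophenol 12 (not isolated)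
Conditions: HCl (4 M in dioxane, 2.5 equiv), 1,4-dioxane, 60 °C, then 100 °C
Reagents that add atoms: none
Why: This is the oxygen analogue of the Fischer indole synthesis (benzofurans from O-aryl hydroxylamines and enolisable ketones, including cyclic 1,3-dicarbonyl compounds), whose nitrogen counterpart on 4-hydroxycoumarins gives indolo[3,2-c]coumarins. Acid-catalysed condensation of 10 at C10 of 6, the ketone-like carbon of the vinylogous acid and much more electrophilic than the lactone C8, should give ene-hydroxylamine 11 with loss of the former 10-OH as water. Protonated 11 then undergoes a charge-accelerated [3,3]-sigmatropic shift through a six-membered transition state over C9=C10–N–O–C1'=C6': the weak N–O bond breaks, the C9–C6' bond (later C6a–C6b) forms between two carbons that are both nucleophilic in the parent enol and phenol, and tautomerisation of the dienone gives aminophenol 12. The new phenolic oxygen, originally the oxygen of 7, adds 5-exo-trig to the C10 iminium tautomer and ammonia leaves as NH4Cl, which closes the furan ring and makes the sequence irreversible by aromatisation; any 12 hydrolysed to the 10-hydroxy compound would close to the same product. No stereocentre is formed. The step needs the shift to go to C6' (para to OBn) and not to C2': C2' lies between the O–N and OBn substituents, so its transition state is a crowded 1,2,3-trisubstituted array, while C6' is equally activated and unhindered. The electron-rich aryloxide is a poor leaving group, so transfer of NH2 to C9 should not compete, and the benzyl ether, the methyl ether and ring E should be stable to HCl in dioxane at 100 °C.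

**Step 6**
Reactants: 13 9-(benzyloxy)-3-methoxy-6H-benzofuro[3,2-c]chromen-6-one bearing a 2,2-dimethyl-3,4-dihydro-2H-pyran ring fused across C1–C2 (ring O on C1)
Product: 14 9-hydroxy-3-methoxy-6H-benzofuro[3,2-c]chromen-6-one bearing a 2,2-dimethyl-3,4-dihydro-2H-pyran ring fused across C1–C2 (ring O on C1), the target
Conditions: H2 (1 atm), 10% Pd/C, EtOAc–THF, rt
Reagents that add atoms: none
Why: Hydrogenolysis of a benzyl aryl ether on Pd/C; the lactone, the aromatic furan/pyranone C6a=C11a bond, the methyl ether and ring E should be inert at 1 atm and room temperature.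

## Compound list

1 | 1-(2,6-dihydroxy-4-methoxyphenyl)ethan-1-one | CC(=O)c1c(O)cc(OC)cc1O | starting material
2 | isoprene (2-methylbuta-1,3-diene) | C=CC(C)=C | starting material
3 | 1-[2,6-dihydroxy-4-methoxy-3-(3-methylbut-2-en-1-yl)phenyl]ethan-1-one | CC(=O)c1c(O)cc(OC)c(CC=C(C)C)c1O | intermediate
4 | 1-(7-hydroxy-5-methoxy-2,2-dimethyl-3,4-dihydro-2H-chromen-8-yl)ethan-1-one | CC(=O)c1c(O)cc(OC)c2c1OC(C)(C)CC2 | intermediate
5 | ethyl 3-(7-hydroxy-5-methoxy-2,2-dimethyl-3,4-dihydro-2H-chromen-8-yl)-3-oxopropanoate | CCOC(=O)CC(=O)c1c(O)cc(OC)c2c1OC(C)(C)CC2 | intermediate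
6 | 10-hydroxy-5-methoxy-2,2-dimethyl-3,4-dihydro-2H,8H-pyrano[2,3-f]chromen-8-one | COc1cc2oc(=O)cc(O)c2c2c1CCC(C)(C)O2 | intermediate
7 | N-hydroxyphthalimide | O=C1N(O)C(=O)c2ccccc12 | starting material
8 | [3-(benzyloxy)phenyl]boronic acid | OB(O)c1cccc(OCc2ccccc2)c1 | starting material
9 | 2-[3-(benzyloxy)phenoxy]isoindoline-1,3-dione | O=C1N(Oc2cccc(OCc3ccccc3)c2)C(=O)c2ccccc12 | intermediate
10 | O-[3-(benzyloxy)phenyl]hydroxylamine | NOc1cccc(OCc2ccccc2)c1 | intermediate
11 | 10-{[3-(benzyloxy)phenoxy]amino}-5-methoxy-2,2-dimethyl-3,4-dihydro-2H,8H-pyrano[2,3-f]chromen-8-one | COc1cc2oc(=O)cc(NOc3cccc(OCc4ccccc4)c3)c2c2c1CCC(C)(C)O2 | intermediate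
12 | 10-amino-9-[4-(benzyloxy)-2-hydroxyphenyl]-5-methoxy-2,2-dimethyl-3,4-dihydro-2H,8H-pyrano[2,3-f]chromen-8-one | COc1cc2oc(=O)c(-c3ccc(OCc4ccccc4)cc3O)c(N)c2c2c1CCC(C)(C)O2 | intermediate
13 | 9-(benzyloxy)-3-methoxy-6H-benzofuro[3,2-c]chromen-6-one bearing a 2,2-dimethyl-3,4-dihydro-2H-pyran ring fused across C1–C2 (ring O on C1) | COc1cc2oc(=O)c3c4ccc(OCc5ccccc5)cc4oc3c2c2c1CCC(C)(C)O2 | intermediate
14 | 9-hydroxy-3-methoxy-6H-benzofuro[3,2-c]chromen-6-one bearing a 2,2-dimethyl-3,4-dihydro-2H-pyran ring fused across C1–C2 (ring O on C1) | COc1cc2oc(=O)c3c4ccc(O)cc4oc3c2c2c1CCC(C)(C)O2 | target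

## Step count and least certain steps

Total step count: 6. Longest linear sequence: 4 steps (steps 1, 2, 5, 6 from 1; equally steps 3, 4, 5, 6 from 7 and 8).

**Step 5 (key step).** Three things may go wrong. Condensation at the peri-flanked, hydrogen-bonded C10 of 6 may be slow, so that acid-induced decomposition of 10 takes over. Part of the [3,3] shift may go to C2', which would lead to the 7-benzyloxy isomer. The deaminative ring closure of 12 may stop short. Fallback, from 6 to 14 by known chemistry with the D-ring regiochemistry fixed by the reagent: 6 is treated with PhI(OAc)2 and Na2CO3 in aqueous methanol to give the phenyliodonium ylide of 6 F1. Palladium-catalysed Suzuki-type coupling of the ylide (Pd(OAc)2, P(t-Bu)3, LiOH, DME–H2O, rt) with commercial [2,4-bis(benzyloxy)phenyl]boronic acid should give 9-[2,4-bis(benzyloxy)phenyl]-10-hydroxy-5-methoxy-2,2-dimethyl-3,4-dihydro-2H,8H-pyrano[2,3-f]chromen-8-one F2. Hydrogenolysis (H2, Pd/C) should give 9-(2,4-dihydroxyphenyl)-10-hydroxy-5-methoxy-2,2-dimethyl-3,4-dihydro-2H,8H-pyrano[2,3-f]chromen-8-one F3, and acid-catalysed cyclodehydration (TsOH, toluene, reflux) closes the furan and returns to the route at 14.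

**Step 1.** Over-alkylation may occur (a second annulation on the remaining OH and its neighbouring ring carbon), as may O-prenylation, because the product is still an electron-rich phenol. Fallback, from 1 to 4: change from Friedel–Crafts alkylation to alkylation of the phenoxide. C-prenylation of 1 with prenyl bromide and DBU in THF (or aqueous KOH) should give 3, which is isolated, and a separate acid-catalysed cyclisation (TsOH, toluene, 80 °C) gives 4. No compound outside the list is made.

**Step 3.** Protodeboronation and oxidative homocoupling of 8 may consume the boronic acid, and the copper-mediated coupling may turn over poorly. Fallback, from 8 to 10 without copper and without 9: oxidation of 8 (H2O2, NaOH, THF) to 3-(benzyloxy)phenol F4, then electrophilic amination of its potassium salt (KOt-Bu, THF, 0 °C) with O-(mesitylsulfonyl)hydroxylamine, which should give 10 directly.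

**Step 4.** Free 10 may be lost on isolation through N–O cleavage or air oxidation of the electron-rich aryloxyamine. Fallback, from 8 to 13 with a bench-stable surrogate: Chan–Lam O-arylation of ethyl N-hydroxyacetimidate with 8 (Cu(OAc)2, pyridine, 1,2-dichloroethane, air) should give ethyl N-[3-(benzyloxy)phenoxy]ethanimidate F5. Under the conditions of step 5 with one equivalent of water, F5 is hydrolysed in the flask to the hydrochloride of 10 and reacts on with 6 to give 13.

## Further compounds

F1 | step 5 | phenyliodonium ylide of 6 (9-phenyliodonio-10-oxido-5-methoxy-2,2-dimethyl-3,4-dihydro-2H,8H-pyrano[2,3-f]chromen-8-one) | COc1cc2oc(=O)c([I+]c3ccccc3)c([O-])c2c2c1CCC(C)(C)O2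
F2 | step 5 | 9-[2,4-bis(benzyloxy)phenyl]-10-hydroxy-5-methoxy-2,2-dimethyl-3,4-dihydro-2H,8H-pyrano[2,3-f]chromen-8-one | COc1cc2oc(=O)c(-c3ccc(OCc4ccccc4)cc3OCc3ccccc3)c(O)c2c2c1CCC(C)(C)O2
F3 | step 5 | 9-(2,4-dihydroxyphenyl)-10-hydroxy-5-methoxy-2,2-dimethyl-3,4-dihydro-2H,8H-pyrano[2,3-f]chromen-8-one | COc1cc2oc(=O)c(-c3ccc(O)cc3O)c(O)c2c2c1CCC(C)(C)O2
F0 | step 1 | none | none
F4 | step 3 | 3-(benzyloxy)phenol | Oc1cccc(OCc2ccccc2)c1
F5 | step 4 | ethyl N-[3-(benzyloxy)phenoxy]ethanimidate | CCOC(C)=NOc1cccc(OCc2ccccc2)c1
A1 | alternative 1 | 9-[4-(benzyloxy)phenyl]-10-hydroxy-5-methoxy-2,2-dimethyl-3,4-dihydro-2H,8H-pyrano[2,3-f]chromen-8-one | COc1cc2oc(=O)c(-c3ccc(OCc4ccccc4)cc3)c(O)c2c2c1CCC(C)(C)O2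
A2 | alternative 2 | 8-{[4-(benzyloxy)-2-hydroxyphenyl]ethynyl}-5-methoxy-2,2-dimethyl-3,4-dihydro-2H-chromen-7-ol | COc1cc(O)c(C#Cc3ccc(OCc4ccccc4)cc3O)c2c1CCC(C)(C)O2
A3 | alternative 3 | 5-methoxy-2,2-dimethyl-8-oxo-3,4-dihydro-2H,8H-pyrano[2,3-f]chromen-10-yl 4-methylbenzenesulfonate | COc1cc2oc(=O)cc(OS(=O)(=O)c3ccc(C)cc3)c2c2c1CCC(C)(C)O2
A4 | alternative 3 | 10-[3-(benzyloxy)phenoxy]-5-methoxy-2,2-dimethyl-3,4-dihydro-2H,8H-pyrano[2,3-f]chromen-8-one | COc1cc2oc(=O)cc(Oc3cccc(OCc4ccccc4)c3)c2c2c1CCC(C)(C)O2
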